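**Remarks before the route**

- Check of structures: the target, the cyclisation precursor and the cyclisation product were compared atom by atom (ring sizes, trans fusion, isoprenoid mapping, configuration at C1, C4 and C5) and needed no correction. The design changes lie after the cyclisation: C10 is kept as a ketone until C6 is esterified, so two free secondary hydroxyls never coexist, and the phenol is masked during both esterifications.
- Assumption 1: daucane numbering is used for all bicyclic compounds (C1 quaternary fusion carbon, C4 isopropyl carbinol, C5 fusion CH, C6, C7, C8=C9, C10); "cis" and "trans" refer to the C1 methyl group unless stated otherwise.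
- Assumption 2: the enzyme-bound tertiary diphosphate 4 is written as the 3R enantiomer, the one whose cisoid conformer should place the central olefin correctly for an anti allylic closure. Its stereocentre becomes the planar C8 of 5, so nothing downstream depends on this choice.
- Assumption 3: 3 is drawn as the free acid and is made, stored and used as its trisammonium salt.

## Structural features

The target is a daucane sesquiterpene diester: a bicyclo[5.3.0]decane in which a cyclopentane (C1–C5) and a cycloheptene (C1, C5, C6, C7, C8, C9, C10, with a trisubstituted C8=C9 olefin carrying a methyl on C8) share the C1–C5 bond. C1 is quaternary (angular methyl), C4 is a tertiary carbinol bearing the isopropyl group, C6 carries the 4-hydroxybenzoate, and C10, which is allylic and next to the quaternary carbon, carries the 3-methylbutanoate. The five stereocentres form one contiguous array C10–C1–C5(–C4)–C6 with descriptors 1S,4S,5S,6R,10S: the ring fusion is trans (C1 methyl anti to C5–H), the C4 hydroxyl is cis to C5–H, and both ester oxygens lie on the face of the C1 methyl. Fragile points are the tertiary alcohol (dehydration), the allylic ester at C10 (ionisation, allylic displacement, hydrogenolysis), two different esters on one ring (hydrolysis, migration) and the free phenol. The real difficulties are the seven-membered ring with its quaternary fusion carbon, the oxygen at C6 on a methylene that no functional group activates, and the need to tell two secondary hydroxyls apart for two different acyl groups. The key step uses the unrearranged head-to-tail isoprenoid skeleton: C10–C9–C8(Me)–C7, C6–C5–C1(Me)–C2 and C3–C4–CMe2 are the three prenyl units of a farnesyl chain. Only the bonds C1–C10 (seven-membered ring), C4–C5 (five-membered ring) and C4–O therefore separate the framework from farnesyl diphosphate.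

## Logic of the disconnections

15 ⇒ 14. The O–Si bond on the phenol is the last bond cut. The phenol must be masked while both esters are made, otherwise the aryl acid would acylate itself. No skeletal simplification results, but the aryl acid becomes a usable acyl donor. The forward step must remove silicon without touching an aryl ester, an allylic alkyl ester or the tertiary alcohol.

14 ⇒ 12 + 13. The acyl C–O bond at C10 is cut. This ester is made late so that the allylic ester meets as few reagents as possible. The cut removes a five-carbon side chain as a commercial acid. The forward step must acylate a hindered secondary allylic hydroxyl without ionising it and must leave the tertiary C4 hydroxyl alone.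

12 ⇒ 11. The C10–H bond is cut, which turns the C10 carbinol into a ketone. This is the device that differentiates the two oxygenated positions: C6 is esterified while C10 is still a carbonyl. It also removes one stereocentre and traces the C10 oxygen to an allylic oxidation. The forward step must deliver hydride 1,2 and from the face anti to the C1 methyl.

11 ⇒ 7 + 10, and 10 ⇒ 8 (through 9). The acyl C–O bond at C6 is cut, and the acid partner is traced to 8 by cutting its two O–Si bonds. The aryl ester is introduced when C6–OH is the only secondary hydroxyl present. The forward coupling must prefer the secondary over the tertiary hydroxyl and must be mild enough that the δ-oxygenated enone does not eliminate.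

7 ⇒ 6. The C6–O bond is cut, a C–H hydroxylation in the forward sense. Polar reagents would approach C6 from the face of the C4 hydroxyl, which is the wrong face, and nothing activates the position. A catalyst that selects one hydrogen by binding is therefore the shortest answer. The cut removes one stereocentre and the only heteroatom at an unactivated site. The forward step must insert oxygen at C6 only, with retention, into the C–H bond cis to the C1 methyl.

6 ⇒ 5. The C10=O bond is cut back to a methylene. C10 is the methylene attached to the CH terminus of the olefin, the usual site of radical allylic oxidation in trisubstituted cycloalkenes. The forward step must prefer C10 over C7 and the C8 methyl.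

5 ⇒ 3 (through 4). The bonds C1–C10 and C4–C5 and the C4–O bond are cut. This opens both rings and removes all three stereocentres of 5, leaving an achiral acyclic chain. The forward step needs a catalyst that ionises the diphosphate, fixes one chain fold, allows a 1,2-hydride shift and places water at C4 from one face; only an enzyme active site is expected to do all of this.

3 ⇒ 2 ⇒ 1. The C–O bond to phosphorus and then the C–Cl bond are cut, ending at a commercial allylic alcohol. The forward steps must substitute at the primary allylic carbon without allylic transposition or loss of olefin geometry.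

## Other disconnections considered

Alternative 1: The cut is made at C9. Removing the bonds C9–C10 and C8–C9 contracts the seven-membered ring to the six-membered ring of a trans-fused six–five bicycle.

- Forward key step: the silyl enol ether A2 (C10(OSiMe3)=C8, the only possible enolisation direction because C1 is quaternary) would take up a methylene from CH2I2/Et2Zn (Simmons–Smith cyclopropanation). FeCl3 would then cleave the old C8–C10 bond by one-electron oxidation, and NaOAc would complete the enone A1 by loss of HCl (Saegusa–Ito-type ring expansion).
- In favour: all of C1, C4, C5 and C6 would be fixed on a rigid bicycle before the seven-membered ring exists. Every reaction type is known. A1 is the doubly protected form of 7, so this plan would join the chosen route at steps 7–10.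
- Against: the precursor must already carry four contiguous stereocentres and the trans fusion, which is the awkward junction for six–five bicycles and would cost a long linear sequence. The tetrasubstituted enol ether next to a quaternary carbon is a slow partner for the zinc carbenoid. FeCl3 is Lewis acidic enough to endanger the 4-methoxybenzyl ether and the tertiary silyl ether.
- Comparison, structure: both plans converge on the same C10 enone, so from there the alternative is the equal of the chosen plan. It is the better plan in needing no C–H hydroxylation at C6 and no catalyst that is still to be found.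
- Comparison, mechanism: it replaces a cationic cascade that builds both rings and three stereocentres by a radical one-carbon insertion that builds no stereocentre.
- Comparison, step economy: it is clearly worse, estimated at about twice the step count with three protecting groups.

Alternative 2: The cut removes C3 as carbon monoxide together with the bonds C1–C5, C2–C3 and C3–C4. This opens both rings and leaves the acyclic enyne A4.

- Forward key step: a Pauson–Khand reaction (Co2(CO)8 followed by an amine N-oxide, or [Rh(CO)2Cl]2 under CO) would join the isopropyl-substituted alkyne, the isopropenyl group and CO. The cyclopentenone A3 results, with the five-membered ring closed by the cycloaddition and the seven-membered ring closed through the tether.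
- In favour: three C–C bonds, both rings and the quaternary C1 would arise in one operation. The C6 and C10 oxygens are already present with their configuration. The Z olefin C8=C9 in the tether holds the reacting ends near each other.
- Against: intramolecular Pauson–Khand closures of seven-membered rings are reluctant with simple alkenes. A 1,1-disubstituted alkene is a poor partner and must here create a quaternary centre. The induction from C6 and C10 to C1 is unknown. A3 also has the wrong oxidation pattern in the five-membered ring: a C3 carbonyl to be removed, and a C4=C5 enone whose polarity directs nucleophiles to C5 and not oxygen to C4. The C4 hydroxyl and the trans C5–H would need several further redox steps.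
- Comparison, structure: the alternative equals the chosen plan in closing both rings in the key step. It is better in bringing C6 and C10 in oxidised form, and worse at C3–C5.
- Comparison, mechanism: it uses a known metal-mediated cycloaddition, a point in its favour over an enzyme to be discovered, but at the edge of its scope.
- Comparison, step economy: the enyne synthesis plus the corrections after cyclisation should exceed the ten steps of the chosen route.

Alternative 3: The cut removes the bonds C1–C5 and C1–C10, which takes C1 out of both rings. The remaining six carbons of the seven-membered ring become a symmetric 2,6-dimethoxy-4-methylphenyl ring attached to C4.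

- Forward key step: the diazoketone A6 with Rh2(OAc)4 would give a rhodium carbenoid at C1 that adds across the ipso–ortho bond C5–C10. The resulting three-membered ring opens by 6π electrocyclisation to the cycloheptatriene A5 (Buchner reaction).
- In favour: the arene supplies six ring carbons with the methyl at C8 and oxygen at both C6 and C10 as enol ethers. Its symmetry removes any regiochemical question. A6 should be reachable in few steps with C4 set by an asymmetric addition. Both ring-forming bonds arise in one catalytic step of a known type.
- Against: a carbenoid with an α-methyl group is prone to 1,2-hydride migration. The bond attacked lies between two fully substituted aromatic carbons. Induction from C4 to the new quaternary C1 is uncertain. A5 is also far from the target in oxidation level: the C2 carbonyl must go, two enol ethers must be hydrolysed and the ketones reduced with the correct facial sense, C5 must receive hydrogen trans to the C1 methyl, and only C8=C9 may survive, all on a triene that can undergo hydrogen shifts.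
- Comparison, structure: it is better than the chosen plan in carrying oxygen at C6 and C10 from the start, and equal in forming both ring-closing bonds in one step.
- Comparison, mechanism: it relies on a precedented carbenoid reaction instead of an enzyme still to be found, but offers no control over C5, C6 and C10.
- Comparison, step economy: the long redox correction after the key step makes it the longer route.

Key step: step 3

## Route

Step 1
Reactants: 1 (2E,6E)-farnesol
Product: 2 (2E,6E)-farnesyl chloride
Conditions: NCS, Me2S, CH2Cl2, −30 → 0 °C
Reagents that add atoms: N-chlorosuccinimide, O=C1CCC(=O)N1Cl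
Why: Corey–Kim chlorination: the chlorosulfonium salt activates the primary allylic alcohol and chloride displaces at the same carbon, so no allylic transposition occurs, the 2E,6E geometry is kept and no stereocentre is formed.

Step 2
Reactants: 2 (2E,6E)-farnesyl chloride
Product: 3 (2E,6E)-farnesyl diphosphate (isolated as its trisammonium salt)
Conditions: (n-Bu4N)3HP2O7, MeCN, rt; Dowex 50W-X8 (NH4+ form), aq NH4HCO3/i-PrOH; lyophilisation, cellulose chromatography
Reagents that add atoms: tris(tetrabutylammonium) hydrogen diphosphate, CCCC[N+](CCCC)(CCCC)CCCC.CCCC[N+](CCCC)(CCCC)CCCC.CCCC[N+](CCCC)(CCCC)CCCC.OP(=O)([O-])OP(=O)([O-])[O-]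
Why: SN2 displacement of the primary allylic chloride by the diphosphate anion; the soluble tetrabutylammonium salt in dry acetonitrile favours direct substitution over allylic transposition, and cation exchange gives the water-soluble ammonium salt that a synthase accepts.

Step 3
Reactants: 3 (2E,6E)-farnesyl diphosphate
Product: 5 (1R,4S,5R)-dauc-8-en-4-ol, via (3R,6E)-nerolidyl diphosphate 4 (not isolated)
Conditions: recombinant dauc-8-en-4-ol synthase (diphosphate-ionising sesquiterpene synthase, purified), MgCl2, HEPES buffer pH 7.5, dithiothreitol, 10% glycerol, pentane overlay, 30 °C
Reagents that add atoms: water, O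
Why: Proposed new method: no characterised synthase is known to release this 4-ol, so the step rests on the closest known reaction type, the enzymatic cyclisation of farnesyl diphosphate to daucane olefins and alcohols, from which it differs only in the last hydride shift and the site of water capture. The Mg2+ cluster of the active site ionises 3, the diphosphate returns to the tertiary carbon (C8) to give enzyme-bound 4, and re-ionisation of the cisoid conformer lets the central olefin bond through its methyl-bearing carbon C1 to the allylic terminus C10, anti to the departing diphosphate. The seven-membered ring thus closes in a 7-endo mode with respect to that olefin (directly or by enlargement of a six-membered bisabolyl-type cation), and the charge arriving at C5 is taken up in a 5-exo closure by C4 of the distal olefin, which leaves a tertiary cation on the isopropyl carbon. A 1,2-hydride shift from C4 moves the charge into the ring and an active-site water adds to C4. C1 and C5 are set together by anti addition across the 6E olefin, so the E geometry of 3 becomes the trans ring fusion, while the absolute sense is imposed by the fold that the active-site contour enforces. The C4 configuration is fixed by the position of the bound water, on the face cis to C5–H. The step needs one fold out of many and the suppression of early deprotonation or early hydration; the achiral substrate secures only the relative configuration C1/C5, and everything else must come from the enzyme, to be sought by mining the transcriptome of the producing plant family and by mutagenesis of known daucane-forming synthases.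

Step 4
Reactants: 5 (1R,4S,5R)-dauc-8-en-4-ol
Product: 6 (1S,4S,5R)-4-hydroxydauc-8-en-10-one
Conditions: Rh2(cap)4 (1 mol %), t-BuOOH (70% aq), K2CO3, CH2Cl2, rt
Reagents that add atoms: tert-butyl hydroperoxide, CC(C)(C)OO
Why: Radical allylic C–H oxidation by tert-butylperoxyl radicals formed on the dirhodium caprolactamate: in trisubstituted cycloalkenes hydrogen is taken from the methylene attached to the CH terminus (here C10), and the resulting allyl radical is oxygenated at its secondary end and collapses to the β-methyl enone. The tertiary alcohol is inert and no stereocentre is created (the C1 descriptor changes from R to S by priority only).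

Step 5
Reactants: 6 (1S,4S,5R)-4-hydroxydauc-8-en-10-one
Product: 7 (1S,4S,5S,6R)-4,6-dihydroxydauc-8-en-10-one
Conditions: P450 BM3 (CYP102A1) variant selected from a mutant panel (cell-free lysate), NADP+ (cat.), D-glucose, glucose dehydrogenase, air, potassium phosphate buffer pH 8.0, 2% DMSO, 25 °C
Reagents that add atoms: dioxygen, O=O
Why: Proposed new method: engineered P450 monooxygenases are known to hydroxylate the methylene δ to the carbonyl of cyclic enones in steroids and unactivated methylenes of sesquiterpenoids, but no variant has been shown to act on a hydroazulenone, so that reaction type is transferred here. The ferryl-oxo haem abstracts the C6 hydrogen cis to the C1 methyl and oxygen rebound follows with retention, so site and face (6R) are set by the binding pose chosen in the screen, while conjugation with the ketone protects C8=C9 from epoxidation.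

Step 6
Reactants: 8 4-hydroxybenzoic acid
Product: 10 4-(tert-butyldimethylsilyloxy)benzoic acid, via tert-butyldimethylsilyl 4-(tert-butyldimethylsilyloxy)benzoate 9 (not isolated)
Conditions: TBSCl (2.2 equiv), imidazole, DMF, rt; then AcOH/THF/H2O, rt
Reagents that add atoms: tert-butyldimethylsilyl chloride, CC(C)(C)[Si](C)(C)Cl
Why: Exhaustive silylation followed by selective hydrolysis of the much more labile silyl ester leaves the aryl silyl ether, so the phenol is masked and the acid is free for carbodiimide coupling.

Step 7
Reactants: 7 (1S,4S,5S,6R)-4,6-dihydroxydauc-8-en-10-one; 10 4-(tert-butyldimethylsilyloxy)benzoic acid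
Product: 11 (1S,4S,5S,6R)-4-hydroxy-10-oxodauc-8-en-6-yl 4-(tert-butyldimethylsilyloxy)benzoate
Conditions: EDC·HCl, DMAP (0.2 equiv), CH2Cl2, 0 °C → rt
Reagents that add atoms: none
Why: Steglich esterification: only the secondary C6 hydroxyl is acylated, the C4 carbinol being tertiary and flanked by the isopropyl group, and C6 keeps its configuration because the bond is formed at oxygen. Cold conditions with little base are chosen so that the δ-acyloxy enone does not lose the ester by vinylogous β-elimination.

Step 8
Reactants: 11 (1S,4S,5S,6R)-4-hydroxy-10-oxodauc-8-en-6-yl 4-(tert-butyldimethylsilyloxy)benzoate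
Product: 12 (1S,4S,5S,6R,10S)-4,10-dihydroxydauc-8-en-6-yl 4-(tert-butyldimethylsilyloxy)benzoate
Conditions: NaBH4, CeCl3·7H2O, MeOH/THF, −78 °C
Reagents that add atoms: none
Why: Luche 1,2-reduction: the pseudo-axial C1 methyl next to the carbonyl shields its own face, so hydride should add anti to it and place the new C10 hydroxyl cis to the methyl (10S), as in reductions of cyclic ketones flanked by an angular methyl. The low temperature spares the aryl silyl ether and the ester.

Step 9
Reactants: 12 (1S,4S,5S,6R,10S)-4,10-dihydroxydauc-8-en-6-yl 4-(tert-butyldimethylsilyloxy)benzoate; 13 3-methylbutanoic acid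
Product: 14 (1S,4S,5S,6R,10S)-4-hydroxy-10-(3-methylbutanoyloxy)dauc-8-en-6-yl 4-(tert-butyldimethylsilyloxy)benzoate
Conditions: EDC·HCl, DMAP, CH2Cl2, rt
Reagents that add atoms: none
Why: Steglich esterification of the only remaining acylable hydroxyl (secondary, allylic); acylation at oxygen keeps the C10 configuration, and the neutral carbodiimide conditions avoid ionisation of the allylic system.

Step 10
Reactants: 14 (1S,4S,5S,6R,10S)-4-hydroxy-10-(3-methylbutanoyloxy)dauc-8-en-6-yl 4-(tert-butyldimethylsilyloxy)benzoate
Product: 15 (1S,4S,5S,6R,10S)-4-hydroxy-10-(3-methylbutanoyloxy)dauc-8-en-6-yl 4-hydroxybenzoate (target, CNP0086724.2)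
Conditions: TBAF, AcOH (1:1), THF, 0 °C
Reagents that add atoms: none
Why: Fluoride cleavage of an aryl silyl ether that carries a para ester is fast at 0 °C; buffering with acetic acid keeps the phenol protonated, so neither ester should be cleaved or migrate and the allylic ester and tertiary alcohol stay untouched.

## Compound list

1 | (2E,6E)-farnesol | CC(C)=CCC/C(C)=C/CC/C(C)=C/CO | starting material
2 | (2E,6E)-farnesyl chloride | CC(C)=CCC/C(C)=C/CC/C(C)=C/CCl | intermediate
3 | (2E,6E)-farnesyl diphosphate (free-acid formula; used as trisammonium salt) | CC(C)=CCC/C(C)=C/CC/C(C)=C/COP(=O)(O)OP(=O)(O)O | intermediate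
4 | (3R,6E)-nerolidyl diphosphate (enzyme-bound, not isolated) | C=C[C@](C)(OP(=O)(O)OP(=O)(O)O)CC/C=C(\C)CCC=C(C)C | intermediate
5 | (1R,4S,5R)-dauc-8-en-4-ol | CC1=CC[C@@]2(C)CC[C@](O)(C(C)C)[C@@H]2CC1 | intermediate
6 | (1S,4S,5R)-4-hydroxydauc-8-en-10-one | CC1=CC(=O)[C@@]2(C)CC[C@](O)(C(C)C)[C@@H]2CC1 | intermediate
7 | (1S,4S,5S,6R)-4,6-dihydroxydauc-8-en-10-one | CC1=CC(=O)[C@@]2(C)CC[C@](O)(C(C)C)[C@@H]2[C@H](O)C1 | intermediate
8 | 4-hydroxybenzoic acid | O=C(O)c1ccc(O)cc1 | starting material
9 | tert-butyldimethylsilyl 4-(tert-butyldimethylsilyloxy)benzoate (not isolated) | CC(C)(C)[Si](C)(C)OC(=O)c1ccc(O[Si](C)(C)C(C)(C)C)cc1 | intermediate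
10 | 4-(tert-butyldimethylsilyloxy)benzoic acid | CC(C)(C)[Si](C)(C)Oc1ccc(C(=O)O)cc1 | intermediate
11 | (1S,4S,5S,6R)-4-hydroxy-10-oxodauc-8-en-6-yl 4-(tert-butyldimethylsilyloxy)benzoate | CC1=CC(=O)[C@@]2(C)CC[C@](O)(C(C)C)[C@@H]2[C@H](OC(=O)c2ccc(O[Si](C)(C)C(C)(C)C)cc2)C1 | intermediate
12 | (1S,4S,5S,6R,10S)-4,10-dihydroxydauc-8-en-6-yl 4-(tert-butyldimethylsilyloxy)benzoate | CC1=C[C@H](O)[C@@]2(C)CC[C@](O)(C(C)C)[C@@H]2[C@H](OC(=O)c2ccc(O[Si](C)(C)C(C)(C)C)cc2)C1 | intermediate
13 | 3-methylbutanoic acid | CC(C)CC(=O)O | starting material
14 | (1S,4S,5S,6R,10S)-4-hydroxy-10-(3-methylbutanoyloxy)dauc-8-en-6-yl 4-(tert-butyldimethylsilyloxy)benzoate | CC1=C[C@H](OC(=O)CC(C)C)[C@@]2(C)CC[C@](O)(C(C)C)[C@@H]2[C@H](OC(=O)c2ccc(O[Si](C)(C)C(C)(C)C)cc2)C1 | intermediate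
15 | (1S,4S,5S,6R,10S)-4-hydroxy-10-(3-methylbutanoyloxy)dauc-8-en-6-yl 4-hydroxybenzoate | CC1=C[C@H](OC(=O)CC(C)C)[C@@]2(C)CC[C@](O)(C(C)C)[C@@H]2[C@H](OC(=O)c2ccc(O)cc2)C1 | target

## Step count and least certain steps

Total: 10 steps. Longest linear sequence: 9 steps (steps 1–5 and 7–10); step 6 is a one-step side branch.

**Step 3 (key step, proposed new method).** The most likely failure is that no enzyme with this product specificity is found, or that the cascade is quenched early: loss of a proton to give olefins, or water capture before the hydride shift. The fold, the hydride shift and the water position all depend on an active site that has not yet been characterised.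

Fallback, from 3 back to 5, by known chemistry:
- A characterised daucane-olefin synthase of the series with the C1 configuration of 5, one that ends the same cascade by loss of a proton, converts 3 into (1R)-dauca-4,8-diene (daucene) F1.
- The chemical task is then a syn addition of H and OH across C4=C5 on the face anti to the C1 methyl while C8=C9 is kept.
- OsO4 (catalytic) with N-methylmorpholine N-oxide in aqueous acetone (Upjohn dihydroxylation) should attack the less hindered trisubstituted olefin first, anti to the C1 methyl, to give (1R,8R,9S)-dauc-4-ene-8,9-diol F2.
- Excess BH3·THF (the diol carried as its borate) adds across the tetrasubstituted olefin with boron at C4, the carbon remote from the quaternary centre, and from the face anti to the angular methyl. NaOH/H2O2 then gives (1R,4S,5R,8R,9S)-daucane-4,8,9-triol F3, with C4–OH and C5–H cis to each other.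
- Thiocarbonyldiimidazole converts the cis-diol into (1R,4S,5R,8R,9S)-4-hydroxydaucane-8,9-diyl thionocarbonate F4.
- P(OMe)3 at reflux (Corey–Winter olefination) restores C8=C9 and gives 5.
- The weak point of this fallback is the regiochemistry of the hydroboration.

**Step 5 (proposed new method).** The most likely failure is hydroxylation at another site (the allylic C7 methylene, the isopropyl group or the five-membered ring), on the other face of C6, or poor conversion through uncoupled cofactor consumption. The selectivity has to be found by screening and is not predictable from the substrate.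

Fallback, from 6 back to 11 (it also replaces step 7), by known chemistry:
- Chloranil in refluxing tert-butanol dehydrogenates 6 across C6–C7, the usual course for a cyclic enone whose other α position is blocked, to the dienone (1S,4S,5R)-4-hydroxydauca-6,8-dien-10-one F5.
- mCPBA (NaHCO3, CH2Cl2, 0 °C) epoxidises the electron-richer γ,δ-double bond, guided by the C4 hydroxyl to its own face, to give (1S,4S,5S,6R,7S)-6,7-epoxy-4-hydroxydauc-8-en-10-one F6.
- Pd2(dba)3·CHCl3/n-Bu3P with HCO2H–Et3N in dioxane (formate hydrogenolysis of a vinyl epoxide) replaces the allylic C7–O bond by C7–H and leaves (1S,4S,5S,6S)-4,6-dihydroxydauc-8-en-10-one F7, the C6 epimer of 7.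
- Mitsunobu esterification of F7 with 10 (PPh3, DIAD, THF, 0 °C) inverts C6 and gives 11 directly.

**Step 8.** The most likely failure is poor facial selectivity of hydride delivery, because a flexible cycloheptenone shields its faces less clearly than a six-membered ring. Some loss of the C6 ester by vinylogous elimination before reduction is also possible.

Fallback, from 11 back to 14 (it also replaces step 9):
- If hydride enters mainly cis to the methyl, the product is the C10 epimer (1S,4S,5S,6R,10R)-4,10-dihydroxydauc-8-en-6-yl 4-(tert-butyldimethylsilyloxy)benzoate F11.
- Mitsunobu esterification of F11 with 13 (PPh3, DIAD, toluene, 0 °C → rt) introduces the acyl group with inversion at the allylic carbon and gives 14.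

**Step 4.** The most likely failure is hydrogen abstraction at C7 or at the C8 methyl in competition with C10, which is hindered by the neighbouring quaternary carbon. Over-oxidation to an ene-dione is a further risk.

Fallback, from 5 back to 6:
- mCPBA gives (1R,4S,5R,8R,9S)-8,9-epoxydaucan-4-ol F8. The face anti to the C1 methyl is expected, but the face is of no consequence.
- Sodium phenylselenide (PhSeSePh, NaBH4, EtOH, reflux) opens the epoxide at the secondary C9 to (1R,4S,5R,8R,9R)-9-(phenylselanyl)daucane-4,8-diol F9.
- H2O2 oxidises the selenide, and the selenoxide eliminates towards C10, the only side that carries hydrogen, to give the tertiary allylic alcohol (1R,4S,5R,8R)-dauc-9-ene-4,8-diol F10.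
- Pyridinium chlorochromate, [C5H5NH][CrO3Cl], in CH2Cl2 effects the oxidative 1,3-transposition (Babler–Dauben oxidation) to 6.

## Further compounds

F1 | step 3 | (1R)-dauca-4,8-diene (daucene) | CC1=CC[C@@]2(C)CCC(C(C)C)=C2CC1
F2 | step 3 | (1R,8R,9S)-dauc-4-ene-8,9-diol | C[C@]1(O)[C@@H](O)C[C@@]2(C)CCC(C(C)C)=C2CC1
F3 | step 3 | (1R,4S,5R,8R,9S)-daucane-4,8,9-triol | C[C@]1(O)[C@@H](O)C[C@@]2(C)CC[C@](O)(C(C)C)[C@@H]2CC1
F4 | step 3 | (1R,4S,5R,8R,9S)-4-hydroxydaucane-8,9-diyl thionocarbonate | C[C@]12OC(=S)O[C@H]1C[C@@]3(C)CC[C@](O)(C(C)C)[C@@H]3CC2
F5 | step 5 | (1S,4S,5R)-4-hydroxydauca-6,8-dien-10-one | CC1=CC(=O)[C@@]2(C)CC[C@](O)(C(C)C)[C@@H]2C=C1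
F6 | step 5 | (1S,4S,5S,6R,7S)-6,7-epoxy-4-hydroxydauc-8-en-10-one | CC1=CC(=O)[C@@]2(C)CC[C@](O)(C(C)C)[C@@H]2[C@H]3O[C@H]31
F7 | step 5 | (1S,4S,5S,6S)-4,6-dihydroxydauc-8-en-10-one | CC1=CC(=O)[C@@]2(C)CC[C@](O)(C(C)C)[C@@H]2[C@@H](O)C1
F8 | step 4 | (1R,4S,5R,8R,9S)-8,9-epoxydaucan-4-ol | C[C@]12O[C@H]1C[C@@]3(C)CC[C@](O)(C(C)C)[C@@H]3CC2
F9 | step 4 | (1R,4S,5R,8R,9R)-9-(phenylselanyl)daucane-4,8-diol | C[C@]1(O)[C@H]([Se]c2ccccc2)C[C@@]3(C)CC[C@](O)(C(C)C)[C@@H]3CC1
F10 | step 4 | (1R,4S,5R,8R)-dauc-9-ene-4,8-diol | C[C@]1(O)C=C[C@@]2(C)CC[C@](O)(C(C)C)[C@@H]2CC1
F11 | step 8 | (1S,4S,5S,6R,10R)-4,10-dihydroxydauc-8-en-6-yl 4-(tert-butyldimethylsilyloxy)benzoate | CC1=C[C@@H](O)[C@@]2(C)CC[C@](O)(C(C)C)[C@@H]2[C@H](OC(=O)c2ccc(O[Si](C)(C)C(C)(C)C)cc2)C1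
A1 | alternative 1 | (1S,4S,5S,6R)-6-[(4-methoxyphenyl)methoxy]-4-(triethylsilyloxy)dauc-8-en-10-one | CC1=CC(=O)[C@@]2(C)CC[C@](O[Si](CC)(CC)CC)(C(C)C)[C@@H]2[C@H](OCc3ccc(OC)cc3)C1
A2 | alternative 1 | (3S,3aS,4R,7aS)-4-[(4-methoxyphenyl)methoxy]-6,7a-dimethyl-3-(propan-2-yl)-3-(triethylsilyloxy)-7-(trimethylsilyloxy)-2,3,3a,4,5,7a-hexahydro-1H-indene | CC1=C(O[Si](C)(C)C)[C@@]2(C)CC[C@](O[Si](CC)(CC)CC)(C(C)C)[C@@H]2[C@H](OCc3ccc(OC)cc3)C1
A3 | alternative 2 | (1S,6R,10S)-6-(tert-butyldimethylsilyloxy)-10-(methoxymethoxy)dauca-4,8-dien-3-one | CC1=C[C@H](OCOC)[C@@]2(C)CC(=O)C(C(C)C)=C2[C@H](O[Si](C)(C)C(C)(C)C)C1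
A4 | alternative 2 | (3S,4Z,7R)-7-(tert-butyldimethylsilyloxy)-3-(methoxymethoxy)-2,5,10-trimethylundeca-1,4-dien-8-yne | CC(C)C#C[C@H](O[Si](C)(C)C(C)(C)C)C/C(C)=C\[C@H](OCOC)C(C)=C
A5 | alternative 3 | (3S,8aS)-3-isopropyl-4,8-dimethoxy-6,8a-dimethyl-3-(triethylsilyloxy)-3,8a-dihydroazulen-1(2H)-one | CC1=CC(OC)=C2[C@@](O[Si](CC)(CC)CC)(C(C)C)CC(=O)[C@]2(C)C(OC)=C1
A6 | alternative 3 | (5S)-2-diazo-5-(2,6-dimethoxy-4-methylphenyl)-6-methyl-5-(triethylsilyloxy)heptan-3-one | CC(=[N+]=[N-])C(=O)C[C@](O[Si](CC)(CC)CC)(C(C)C)c1c(OC)cc(C)cc1OC
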